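**Assumptions (one line):** The absolute configuration is taken as drawn in the target SMILES, and locants use eremophilane numbering (C1 to C15). The C4 and C7 stereocentres are α to a carbonyl and epimerisable; I assume they settle in the observed equatorial sense.

## Retrosynthetic overview
1. Integric acid is the C1 (2E,4S)-2,4-dimethyloct-2-enoate of a 1-hydroxy-8-oxo-eremophil-9-en-15-oic acid. The C15 acid is masked as a t-Bu ester and the C12 α-methylene aldehyde is made last.
2. The α-methylene aldehyde comes from C7–CH2CHO by Mannich-type methylenation. That aldehyde comes from a C7-allyl group by oxidative cleavage, and the allyl group from kinetic α′-alkylation of the enone.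
3. The C1 oxygen comes from γ-hydroxylation of the Δ9(10)-8-one via its linear silyl dienol ether. C5 is quaternary, so C1 is the only γ-CH2.
4. C15 CO2tBu is a one-carbon homologation of the saturated C4 ketone of (S)-Wieland–Miescher ketone. Both rings and the C5 quaternary methyl stereocentre come ready-made from that ketone.
5. The acyl side chain, (S)-2-methylhexanal followed by HWE, is built separately and joined by esterification.

## Route

**Step 1**
Reactants: 1 (S)-Wieland–Miescher ketone; 2 (methoxymethyl)triphenylphosphonium chloride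
Product: 3 C4-methoxymethylene enone (C4=CH-OMe, enone intact, C5 stereocentre retained)
Conditions: KOt-Bu, THF, 0 °C → rt
Reagents that add atoms: 2, COC[P+](c1ccccc1)(c1ccccc1)c1ccccc1.[Cl-]
Why: Wittig methoxymethylenation. The enone carbonyl is deactivated by conjugation, so the saturated C4 ketone reacts selectively, as with a 17-ketone in the presence of a Δ4-3-ketone in steroids.

**Step 2**
Reactants: 3
Product: 4 C4-carbaldehyde enone, CHO cis to the C5-Me (equatorial)
Conditions: 2 M HCl, THF, rt
Reagents that add atoms: water, O
Why: Enol ether hydrolysis. C4 is protonated axially, anti to the axial angular methyl, so CHO ends up equatorial and cis to Me, which is the target C4 configuration. The α-centre equilibrates to this isomer under the acidic conditions.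

**Step 3**
Reactants: 4
Product: 5 C4-carboxylic acid enone
Conditions: NaClO2, NaH2PO4, 2-methyl-2-butene, t-BuOH/H2O, rt
Reagents that add atoms: sodium chlorite, [Na+].[O-]Cl=O
Why: Pinnick oxidation. It is mild and non-basic, so C4 is not epimerised, and the enone survives because the scavenger traps HOCl.

**Step 4**
Reactants: 5
Product: 6 C4 tert-butyl ester enone
Conditions: Boc2O, DMAP (cat.), t-BuOH, 40 °C
Reagents that add atoms: tert-butanol, CC(C)(C)O (the Boc2O activator leaves no atoms in the product)
Why: Boc2O/DMAP esterification through the mixed anhydride. The t-Bu ester withstands LDA, silyl triflate/Et3N, OsO4 and Et3N, and is cleaved by TFA at the end without touching the C1 ester.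

**Step 5**
Reactants: 6; 7 allyl bromide
Product: 8 7-allyl enone, allyl equatorial and trans to the C5-Me
Conditions: LDA, THF, –78 °C; then allyl bromide, DMPU, –78 → –20 °C
Reagents that add atoms: allyl bromide, C=CCBr
Why: Kinetic α′-enolate alkylation. LDA deprotonates the enone CH2 at C7 (ketone more acidic than the t-Bu ester), and the 1,3-diaxial axial Me disfavours axial attack. C7 is epimerisable and settles equatorial (DBU, rt if needed).

**Step 6**
Reactants: 8
Product: 9 1-hydroxy enone, 1-OH axial and cis to the C5-Me (1R)
Conditions: (i) TBSOTf, Et3N, CH2Cl2, 0 °C; (ii) mCPBA (1.05 equiv), NaHCO3, –78 °C; (iii) HF·pyridine, THF, 0 °C (one pot)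
Reagents that add atoms: mCPBA, OOC(=O)c1cccc(Cl)c1 (O only; TBS is removed)
Why: Steroid-type γ-hydroxylation (cf. 6β-hydroxylation of Δ4-3-ketones). The linear silyl dienol ether forms toward C1 only, and epoxidation of its terminal C1=C10 bond then opening gives the γ-hydroxy enone. Oxygen is delivered axially on the same face as the angular Me. The allyl alkene and t-Bu ester tolerate 1 equiv of peracid at –78 °C.

**Step 7**
Reactants: 10 (S)-4-benzyloxazolidin-2-one; 11 hexanoyl chloride
Product: 12 (S)-4-benzyl-3-hexanoyloxazolidin-2-one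
Conditions: n-BuLi, THF, –78 °C
Reagents that add atoms: hexanoyl chloride, CCCCCC(=O)Cl
Why: N-acylation of the lithiated Evans auxiliary.

**Step 8**
Reactants: 12; 13 iodomethane
Product: 14 (S)-4-benzyl-3-[(S)-2-methylhexanoyl]oxazolidin-2-one
Conditions: NaHMDS, THF, –78 °C; then MeI
Reagents that add atoms: iodomethane, CI
Why: Evans asymmetric alkylation. The chelated Z-enolate is attacked by MeI anti to the benzyl group, which sets the (S) centre.

**Step 9**
Reactants: 14
Product: 15 (S)-2-methylhexan-1-ol
Conditions: LiBH4, THF/H2O, 0 °C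
Reagents that add atoms: none
Why: Reductive removal of the auxiliary, which is recovered. The α-stereocentre is not enolised.

**Step 10**
Reactants: 15
Product: 16 (S)-2-methylhexanal
Conditions: Dess–Martin periodinane, NaHCO3, CH2Cl2, 0 °C
Reagents that add atoms: none
Why: Buffered mild oxidation of the primary alcohol, which avoids racemising the α-branched aldehyde (used crude).

**Step 11**
Reactants: 16; 17 triethyl 2-phosphonopropionate
Product: 18 ethyl (2E,4S)-2,4-dimethyloct-2-enoate
Conditions: LiCl, DBU, MeCN, rt
Reagents that add atoms: triethyl 2-phosphonopropionate, CCOC(=O)C(C)P(=O)(OCC)OCC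
Why: Masamune–Roush HWE olefination, E-selective for the trisubstituted enoate. The mild conditions avoid epimerising C4′.

**Step 12**
Reactants: 18
Product: 19 (2E,4S)-2,4-dimethyloct-2-enoic acid
Conditions: LiOH, THF/MeOH/H2O, 50 °C
Reagents that add atoms: lithium hydroxide, [Li+].[OH-]
Why: Saponification. The γ-stereocentre and the E-alkene are not involved.

**Step 13**
Reactants: 9; 19
Product: 20 C1 (2E,4S)-2,4-dimethyloct-2-enoate, C4 t-Bu ester, 7-allyl
Conditions: 2,4,6-Cl3C6H2COCl, Et3N, THF, rt; then 9, DMAP, toluene, 60 °C
Reagents that add atoms: none (acid 19 is the reactant; the Yamaguchi reagent leaves no atoms)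
Why: Yamaguchi esterification through the mixed anhydride. The C1–O bond is not broken, so C1 configuration is retained. The hindered axial alcohol needs DMAP and heat.

**Step 14**
Reactants: 20
Product: 21 C7–CH2CHO aldehyde
Conditions: OsO4 (5 mol%), NaIO4, 2,6-lutidine, dioxane/H2O, rt
Reagents that add atoms: sodium periodate, [Na+].[O-]I(=O)(=O)=O
Why: Lemieux–Johnson cleavage. OsO4 is selective for the monosubstituted alkene over the electron-poor enone and enoate.

**Step 15**
Reactants: 21; 22 Eschenmoser's salt
Product: 23 t-Bu ester of integric acid (α-methylene aldehyde installed)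
Conditions: Me2N+=CH2 I–, Et3N, CH2Cl2, rt
Reagents that add atoms: Eschenmoser's salt, C[N+](C)=C.[I-] (supplies the =CH2 carbon)
Why: Mannich-type α-methylenation of an aldehyde, which gives the α-methylene aldehyde by addition then elimination of Me2NH. The ketone, esters and enone are untouched, and C7 re-equilibrates to the equatorial isomer.

**Step 16**
Reactants: 23
Product: 24 integric acid
Conditions: TFA, CH2Cl2, 0 °C → rt
Reagents that add atoms: none
Why: Acidolysis of the t-Bu ester (E1, loss of isobutylene). The C1 allylic ester is deactivated toward ionisation by the enone, and the acrolein tolerates brief dilute TFA.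

## Compound list
1 | (S)-Wieland–Miescher ketone | C1C[C@@]2(C)C(=CC1=O)CCCC2=O | starting material
2 | (methoxymethyl)triphenylphosphonium chloride | COC[P+](c1ccccc1)(c1ccccc1)c1ccccc1.[Cl-] | starting material
3 | (8aS)-1-(methoxymethylidene)-8a-methyl-1,2,3,4,8,8a-hexahydronaphthalen-6(7H)-one | C1C[C@@]2(C)C(=CC1=O)CCCC2=COC | intermediate
4 | C4-CHO enone, CHO cis to the angular Me | C1C[C@@]2(C)C(=CC1=O)CCC[C@@H]2C=O | intermediate
5 | C4-COOH enone | C1C[C@@]2(C)C(=CC1=O)CCC[C@@H]2C(=O)O | intermediate
6 | C4-CO2tBu enone | C1C[C@@]2(C)C(=CC1=O)CCC[C@@H]2C(=O)OC(C)(C)C | intermediate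
7 | allyl bromide | C=CCBr | starting material
8 | 7α-allyl enone t-Bu ester | C=CC[C@@H]1C[C@@]2(C)C(=CC1=O)CCC[C@@H]2C(=O)OC(C)(C)C | intermediate
9 | 1-hydroxy (axial, 1R) enone t-Bu ester | C=CC[C@@H]1C[C@@]2(C)C(=CC1=O)[C@H](O)CC[C@@H]2C(=O)OC(C)(C)C | intermediate
10 | (S)-4-benzyloxazolidin-2-one | O=C1N[C@@H](Cc2ccccc2)CO1 | starting material
11 | hexanoyl chloride | CCCCCC(=O)Cl | starting material
12 | (S)-4-benzyl-3-hexanoyloxazolidin-2-one | CCCCCC(=O)N1[C@@H](Cc2ccccc2)COC1=O | intermediate
13 | iodomethane | CI | starting material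
14 | (S)-4-benzyl-3-[(S)-2-methylhexanoyl]oxazolidin-2-one | CCCC[C@H](C)C(=O)N1[C@@H](Cc2ccccc2)COC1=O | intermediate
15 | (S)-2-methylhexan-1-ol | CCCC[C@H](C)CO | intermediate
16 | (S)-2-methylhexanal | CCCC[C@H](C)C=O | intermediate
17 | triethyl 2-phosphonopropionate | CCOC(=O)C(C)P(=O)(OCC)OCC | starting material
18 | ethyl (2E,4S)-2,4-dimethyloct-2-enoate | CCOC(=O)/C(C)=C/[C@@H](C)CCCC | intermediate
19 | (2E,4S)-2,4-dimethyloct-2-enoic acid | O=C(O)/C(C)=C/[C@@H](C)CCCC | intermediate
20 | C1-acyl ester, 7-allyl, C4 t-Bu ester | C=CC[C@@H]1C[C@@]2(C)C(=CC1=O)[C@H](OC(=O)/C(C)=C/[C@@H](C)CCCC)CC[C@@H]2C(=O)OC(C)(C)C | intermediate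
21 | C7–CH2CHO aldehyde, t-Bu ester | O=CC[C@@H]1C[C@@]2(C)C(=CC1=O)[C@H](OC(=O)/C(C)=C/[C@@H](C)CCCC)CC[C@@H]2C(=O)OC(C)(C)C | intermediate
22 | Eschenmoser's salt | C[N+](C)=C.[I-] | starting material
23 | integric acid t-Bu ester | C=C(C=O)[C@@H]1C[C@@]2(C)C(=CC1=O)[C@H](OC(=O)/C(C)=C/[C@@H](C)CCCC)CC[C@@H]2C(=O)OC(C)(C)C | intermediate
24 | integric acid (1R,4S,5R,7S) | C=C(C=O)[C@@H]1C[C@@]2(C)C(=CC1=O)[C@H](OC(=O)/C(C)=C/[C@@H](C)CCCC)CC[C@@H]2C(=O)O | target

## Totals
- Total steps: 16 (6 on the core, 6 on the side-chain branch, then coupling and 3 finishing steps).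
- Longest linear sequence: 10 steps (1 → 3 → 4 → 5 → 6 → 8 → 9 → 20 → 21 → 23 → 24).

## Three steps most likely to fail
1. **Step 6 (γ-hydroxylation: regiochemistry and face).** The α-oxidation (C9) by-product and the 1-epimer are the concerns. Fallback: run the oxidation before allylation, by CrO3·3,5-dimethylpyrazole allylic oxidation of 6 to the C1 ketone (ene-dione). Reduce with NaBH4/CeCl3 from the face anti to the C5-Me to give the axial 1-OH, then TBS-protect, allylate, and continue.
2. **Step 1 (chemoselective Wittig at the saturated ketone).** The ylide may attack the enone carbonyl or enolise it. Fallback: selectively ketalise the C4 ketone (ethylene glycol, TsOH, rt) and do the γ-hydroxylation and allylation on the ketal. Then remove the ketal and install C15 by Corey–Chaykovsky epoxidation (Me3S+ I–, NaH) and Meinwald rearrangement to the C4 aldehyde, instead of the Wittig route.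
3. **Step 13 (acylation of the hindered axial C1–OH).** This alcohol is 1,3-diaxial to the angular Me. Fallback: esterify C1–OH with the small phosphonate acid (EtO)2P(O)CH(Me)CO2H (EDC, DMAP). Then build the (E)-enoate in place by intermolecular HWE (LiCl, DBU) with aldehyde 16.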